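The readings were generated by integration for substances that don't exist, and the scatter is random.

The target runs in step with the intermediate in Thursday's flask, at 0.604 of it at 0.333 h and 0.613 of it at 10.0 h, so the argument can follow the intermediate.

| flask | substrate | remark | time |
|---|---|---|---|
| Thursday's | 0.12 M | the very flask that is asked about, followed so far |  |
| Tuesday's | 0.18 M | run made earlier |  |
| flask | 0.12 M |  | 30 h |

| run | time / h | intermediate / % | target / % |
|---|---|---|---|
| Thursday's | 0.100 | 5.0 | 2.8 |
| Thursday's | 0.333 | 9.1 | 5.5 |
| Thursday's | 1.00 | 6.6 | 4.1 |
| Thursday's | 3.00 | 5.1 | 3.7 |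
| Thursday's | 10.0 | 6.2 | 3.8 |
| Tuesday's | 0.333 | 9.1 | 5.4 |
| Tuesday's | 1.00 | 6.8 | 4.4 |
| Tuesday's | 3.00 | 5.2 | 2.7 |
| Tuesday's | 10.0 | 6.1 | 4.3 |
| Tuesday's | 30.0 | 7.2 | 4.1 |

(scatter of a reading: 0.3 percentage points)

- the moment within 30 h at which there is most intermediate
- the amount of intermediate, in percent of the substrate charged, at that time

- the earlier runs were read with a standard deviation of 0.3 percentage points

Percent readings at equal times agree across the two charges, 6.2% and 6.1% of intermediate at 10.0 h, so Tuesday's run stands in for Thursday's flask beyond its last reading. The highest reading, 9.1% at 0.333 h in both runs, is an early peak, but the intermediate climbs again after 3.00 h. For the best moment to lie at the end of the allowed time instead, Tuesday's 7.2% at 30.0 h would have to pass that peak, and it stands 1.9 points short, against a scatter of 0.3 points. Its last rise is 1.1 points in 20.0 h, at 0.428 of the pace of the interval before. At that last pace the gap would take 34.5 h more. This closing time, the gap over the last pace, is longer than the whole allowed 30 h. The reckoning here therefore keeps the best moment in the early peak, near 0.333 h, at about 9.1%.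

The forecast gives 0.33 h (0.2 h to 0.55 h) and 9.4% (8.9% to 10.5%): “The maximum is therefore the early transient”.

Thursday's flask reaches its highest intermediate, 9.00%, at 0.418 h.

    substrate ⇌ dormant form (K = 3.00, k = 0.0169 min⁻¹)
    intermediate ⇌ target (K = 0.640, k = 1.95 min⁻¹)
    intermediate ⇌ isomer of the product (K = 13.0, k = 0.0982 min⁻¹)
    substrate → intermediate (k = 0.0177 min⁻¹)

At 30.0 h Thursday's flask holds 6.81% of intermediate, which is being made 1.05 times faster than it is used up, each step taken net. Reckoned at Tuesday's last pace, its gap of 2.2 points comes to 39.9 h. A neighbouring flask with the same amounts and temperature is read at 3.0 d, which is 42.0 h past the allowed time and beyond the closing time of 34.5 h, and there the intermediate stands at 6.83% against a highest amount of 9.00%.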